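**Retrosynthetic overview**

- The linoleate ester is cut last (C1–O acyl bond): the target comes from the (2R)-1,3-diol and linoleic acid by selective acylation of the primary hydroxyl.
- The diol comes from an α-(indol-3-yl) acyl oxazolidinone in which C1 is raised to the acyl level and the tertiary hydroxyl is a triethylsilyl ether.
- Key disconnection: the bond between indole C3 and side-chain C2, made by copper-mediated oxidative heterocoupling of N-unprotected 6-prenylindole with the chelated Z-enolate of a chiral imide; this joins the two fragments, sets the only stereocenter and needs no protecting or activating group on the indole.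
- Enabling feature: C3 of the pyrrole ring of the indole is the enamine-type carbon next to the free N1–H, and side-chain C2 lies α to the oxygen-bearing C1; with C1 as an acyl carbon both atoms are carbanion-type centres that a two-electron oxidant can join.
- No ring is formed: the benzene and pyrrole rings of the indole are bought as 6-bromoindole (prenylated by Stille coupling); the imide comes from an N-acetyl oxazolidinone and acetone.

Key step: step 4

Assumption (chemistry): the copper-mediated coupling is taken to follow the facial sense of alkylations of lithium-chelated Z-enolates of (4S)-4-benzyloxazolidinone imides (new bond anti to benzyl); should the opposite sense be found, the (4R)-auxiliary is used in steps 2 to 5.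

**Route**

Step 1
Reactants: 1 6-bromo-1H-indole; 2 tributyl(3-methylbut-2-en-1-yl)stannane
Product: 3 6-(3-methylbut-2-en-1-yl)-1H-indole
Conditions: Pd(PPh3)4 (5 mol %), DMF, 100 °C
Reagents that add atoms: none
Why: Stille coupling, in which zerovalent palladium inserts into the C6–Br bond, the allylic stannane transmetalates and reductive elimination at the unsubstituted allyl terminus should give the linear prenyl arene, the free N–H being tolerated.

Step 2
Reactants: 4 (4S)-3-acetyl-4-benzyl-1,3-oxazolidin-2-one; 5 acetone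
Product: 7 (4S)-4-benzyl-3-(3-hydroxy-3-methylbutanoyl)-1,3-oxazolidin-2-one, via lithium enolate 6 (not isolated)
Conditions: LiN(iPr)2, THF, −78 °C; acetone, −78 °C; AcOH quench at −78 °C
Reagents that add atoms: none
Why: Acetate aldol addition of an imide lithium enolate to a ketone, which should give the tertiary β-hydroxy imide when quenched cold to prevent retro-aldol cleavage; no stereocenter is formed.

Step 3
Reactants: 7 (4S)-4-benzyl-3-(3-hydroxy-3-methylbutanoyl)-1,3-oxazolidin-2-one
Product: 8 (4S)-4-benzyl-3-{3-methyl-3-[(triethylsilyl)oxy]butanoyl}-1,3-oxazolidin-2-one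
Conditions: Et3SiOTf, 2,6-lutidine, CH2Cl2, −78 → 0 °C
Reagents that add atoms: triethylsilyl trifluoromethanesulfonate, CC[Si](CC)(CC)OS(=O)(=O)C(F)(F)F
Why: Silylation of a tertiary alcohol with a silyl triflate and a hindered base, which masks the hydroxyl so that step 4 deprotonates only the α-CH2 and the indole N–H and the aldolate cannot fragment or attack the ring carbonyl.

Step 4
Reactants: 3 6-(3-methylbut-2-en-1-yl)-1H-indole (2 equiv, excess recovered); 8 (4S)-4-benzyl-3-{3-methyl-3-[(triethylsilyl)oxy]butanoyl}-1,3-oxazolidin-2-one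
Product: 11 (4S)-4-benzyl-3-{(2S)-3-methyl-2-[6-(3-methylbut-2-en-1-yl)-1H-indol-3-yl]-3-[(triethylsilyl)oxy]butanoyl}-1,3-oxazolidin-2-one, via lithium Z-enolate 9 (not isolated), via lithium 6-prenylindol-1-ide 10 (not isolated)
Conditions: LiN(SiMe3)2 (3.3 equiv), THF, −78 °C; then Cu(O2CCH(Et)Bu)2 (copper bis(2-ethylhexanoate), 2.2 equiv), −78 → −20 °C; aq NH4Cl quench cold
Reagents that add atoms: none
Why: LiN(SiMe3)2 turns 8 into the lithium-chelated Z-enolate 9 and 3 into the indolide 10; both bind divalent copper, inner-sphere one-electron oxidation of the enolate gives a copper-bound α-acyl radical that is trapped at C3 of the indolide, a second divalent copper takes the second electron, and the 3H-indole formed tautomerises to the 1H-indole. The closest known reaction type is the copper-mediated oxidative heterocoupling of N-unprotected indoles with lithium enolates of ketones, esters, amides and chiral imides (direct indole–carbonyl coupling). No ring is closed. The new stereocenter, C2 of the acyl chain, is controlled by the (4S)-benzyl group of the chelated Z-enolate, which screens one face so that the indole bonds anti to benzyl and should give the (2S)-imide, which becomes the (2R)-centre of the target after step 5 without any change in geometry. The step needs hetero- over homocoupling, secured by the excess of 10, C3 over N1 or C2 attack, secured by the enamine-type C3 of the N-metalated pyrrole ring, and an enolate that does not lose silanolate by β-elimination, secured by −78 °C and the poor leaving-group ability of the tertiary silyl ether. The prenyl alkene, the silyl ether and the oxazolidinone are inert to the amide base and to the oxidant.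

Step 5
Reactants: 11 (4S)-4-benzyl-3-{(2S)-3-methyl-2-[6-(3-methylbut-2-en-1-yl)-1H-indol-3-yl]-3-[(triethylsilyl)oxy]butanoyl}-1,3-oxazolidin-2-one
Product: 12 (2R)-3-methyl-2-[6-(3-methylbut-2-en-1-yl)-1H-indol-3-yl]-3-[(triethylsilyl)oxy]butan-1-ol
Conditions: LiBH4, THF, 0 °C
Reagents that add atoms: none
Why: Reductive cleavage of an N-acyl oxazolidinone by hydride attack at the exocyclic carbonyl, which should give the primary alcohol and return the auxiliary under non-basic conditions that leave the α-stereocenter untouched (the descriptor changes from S to R only through the CIP priorities).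

Step 6
Reactants: 12 (2R)-3-methyl-2-[6-(3-methylbut-2-en-1-yl)-1H-indol-3-yl]-3-[(triethylsilyl)oxy]butan-1-ol
Product: 13 (2R)-3-methyl-2-[6-(3-methylbut-2-en-1-yl)-1H-indol-3-yl]butane-1,3-diol
Conditions: HF·pyridine, pyridine, THF, 0 °C → rt
Reagents that add atoms: none
Why: Fluoride-mediated desilylation, buffered with pyridine so that the tertiary alcohol next to the indolyl-bearing carbon is released without acid-promoted ionisation or hydration of the prenyl alkene.

Step 7
Reactants: 13 (2R)-3-methyl-2-[6-(3-methylbut-2-en-1-yl)-1H-indol-3-yl]butane-1,3-diol; 14 (9Z,12Z)-octadeca-9,12-dienoic acid (linoleic acid)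
Product: 15 (2R)-3-hydroxy-3-methyl-2-[6-(3-methylbut-2-en-1-yl)-1H-indol-3-yl]butyl (9Z,12Z)-octadeca-9,12-dienoate
Conditions: DCC (1.1 equiv), DMAP (0.1 equiv), CH2Cl2, 0 °C → rt, under argon
Reagents that add atoms: none
Why: Steglich esterification, which should acylate the primary hydroxyl selectively over the tertiary hydroxyl and the indole N–H under neutral conditions that leave the skipped Z,Z-diene in place.

**Compound list**

1 | 6-bromo-1H-indole | Brc1ccc2cc[nH]c2c1 | starting material
2 | tributyl(3-methylbut-2-en-1-yl)stannane | CCCC[Sn](CCCC)(CCCC)CC=C(C)C | starting material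
3 | 6-(3-methylbut-2-en-1-yl)-1H-indole | CC(C)=CCc1ccc2cc[nH]c2c1 | intermediate
4 | (4S)-3-acetyl-4-benzyl-1,3-oxazolidin-2-one | CC(=O)N1C(=O)OC[C@@H]1Cc1ccccc1 | starting material
5 | acetone | CC(C)=O | starting material
6 | lithium enolate of 4 | [Li+].C=C([O-])N1C(=O)OC[C@@H]1Cc1ccccc1 | intermediate
7 | (4S)-4-benzyl-3-(3-hydroxy-3-methylbutanoyl)-1,3-oxazolidin-2-one | CC(C)(O)CC(=O)N1C(=O)OC[C@@H]1Cc1ccccc1 | intermediate
8 | (4S)-4-benzyl-3-{3-methyl-3-[(triethylsilyl)oxy]butanoyl}-1,3-oxazolidin-2-one | CC[Si](CC)(CC)OC(C)(C)CC(=O)N1C(=O)OC[C@@H]1Cc1ccccc1 | intermediate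
9 | lithium Z-enolate of 8 | [Li+].CC[Si](CC)(CC)OC(C)(C)/C=C(\[O-])N1C(=O)OC[C@@H]1Cc1ccccc1 | intermediate
10 | lithium 6-(3-methylbut-2-en-1-yl)indol-1-ide | [Li+].CC(C)=CCc1ccc2cc[n-]c2c1 | intermediate
11 | (4S)-4-benzyl-3-{(2S)-3-methyl-2-[6-(3-methylbut-2-en-1-yl)-1H-indol-3-yl]-3-[(triethylsilyl)oxy]butanoyl}-1,3-oxazolidin-2-one | O=C(N1C(=O)OC[C@@H]1Cc1ccccc1)[C@@H](c1c[nH]c2cc(CC=C(C)C)ccc12)C(C)(C)O[Si](CC)(CC)CC | intermediate
12 | (2R)-3-methyl-2-[6-(3-methylbut-2-en-1-yl)-1H-indol-3-yl]-3-[(triethylsilyl)oxy]butan-1-ol | OC[C@@H](c1c[nH]c2cc(CC=C(C)C)ccc12)C(C)(C)O[Si](CC)(CC)CC | intermediate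
13 | (2R)-3-methyl-2-[6-(3-methylbut-2-en-1-yl)-1H-indol-3-yl]butane-1,3-diol | OC[C@@H](c1c[nH]c2cc(CC=C(C)C)ccc12)C(C)(C)O | intermediate
14 | (9Z,12Z)-octadeca-9,12-dienoic acid | CCCCC/C=C\C/C=C\CCCCCCCC(=O)O | starting material
15 | (2R)-3-hydroxy-3-methyl-2-[6-(3-methylbut-2-en-1-yl)-1H-indol-3-yl]butyl (9Z,12Z)-octadeca-9,12-dienoate | CCCCC/C=C\C/C=C\CCCCCCCC(=O)OC[C@@H](c1c[nH]c2cc(CC=C(C)C)ccc12)C(C)(C)O | target

**Step count and risks**

Total steps: 7. Longest linear sequence: 6 steps (from 4 through steps 2 to 7).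

Most likely to fail:

1. Step 4. The enolate or the indolide may homocouple, the enolate may lose silanolate by β-elimination before it is oxidised, bond formation at the congested carbon next to the fully substituted centre may be slow, or facial selectivity may be poor. The fallback sets out from 3 and comes back at 13; it builds the same stereocenter by an aldol reaction instead.
   - Copper-catalysed C3–H functionalisation of 3 with ethyl diazoacetate (Cu(OTf)2, CH2Cl2) would give ethyl 2-[6-(3-methylbut-2-en-1-yl)-1H-indol-3-yl]acetate F1.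
   - Saponification (LiOH, THF/H2O) would give 2-[6-(3-methylbut-2-en-1-yl)-1H-indol-3-yl]acetic acid F2.
   - Activation with pivaloyl chloride and Et3N would give 2-[6-(3-methylbut-2-en-1-yl)-1H-indol-3-yl]acetic pivalic anhydride F3, which acylates (4R)-4-benzyl-1,3-oxazolidin-2-one in the presence of LiCl to (4R)-4-benzyl-3-{2-[6-(3-methylbut-2-en-1-yl)-1H-indol-3-yl]acetyl}-1,3-oxazolidin-2-one F4.
   - Double deprotonation (LiN(iPr)2, 2.1 equiv, THF, −78 °C) would give the dilithium N,O-dianion of F4 (Z-enolate) F5, which adds to acetone 5 anti to the benzyl group through the lithium-chelated enolate to give (4R)-4-benzyl-3-{(2S)-3-hydroxy-3-methyl-2-[6-(3-methylbut-2-en-1-yl)-1H-indol-3-yl]butanoyl}-1,3-oxazolidin-2-one F6.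
   - LiBH4 (THF, 0 °C) then gives 13 directly.

2. Step 5. Hydride may attack the ring carbonyl of the congested imide and open the oxazolidinone, or the reduction may stall. The fallback sets out from 11 and comes back at 12: hydrolysis with LiOH/H2O2 (THF/H2O, 0 °C), where hydroperoxide attacks the exocyclic carbonyl selectively, would give (2S)-3-methyl-2-[6-(3-methylbut-2-en-1-yl)-1H-indol-3-yl]-3-[(triethylsilyl)oxy]butanoic acid F7, which LiAlH4 (THF, 0 °C) reduces to 12.

3. Step 1. Allyl transposition during transmetalation or reductive elimination may give the reverse-prenyl (1,1-dimethylallyl) isomer, or the stannane may be lost by protodestannylation. The fallback sets out from 1 and comes back at 3, with the polarity inverted.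
   - N-silylation (NaH, iPr3SiCl, THF) would give 6-bromo-1-(triisopropylsilyl)-1H-indole F8.
   - Bromine–lithium exchange (t-BuLi, 2 equiv, THF, −78 °C) would give 6-lithio-1-(triisopropylsilyl)-1H-indole F9.
   - Alkylation with 1-bromo-3-methylbut-2-ene at its primary carbon would give 6-(3-methylbut-2-en-1-yl)-1-(triisopropylsilyl)-1H-indole F10.
   - Bu4NF (THF) then returns 3.

**Further compounds**

F1 | step 4 | ethyl 2-[6-(3-methylbut-2-en-1-yl)-1H-indol-3-yl]acetate | CCOC(=O)Cc1c[nH]c2cc(CC=C(C)C)ccc12
F2 | step 4 | 2-[6-(3-methylbut-2-en-1-yl)-1H-indol-3-yl]acetic acid | OC(=O)Cc1c[nH]c2cc(CC=C(C)C)ccc12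
F3 | step 4 | 2-[6-(3-methylbut-2-en-1-yl)-1H-indol-3-yl]acetic pivalic anhydride | CC(C)(C)C(=O)OC(=O)Cc1c[nH]c2cc(CC=C(C)C)ccc12
F4 | step 4 | (4R)-4-benzyl-3-{2-[6-(3-methylbut-2-en-1-yl)-1H-indol-3-yl]acetyl}-1,3-oxazolidin-2-one | O=C(Cc1c[nH]c2cc(CC=C(C)C)ccc12)N1C(=O)OC[C@H]1Cc1ccccc1
F5 | step 4 | dilithium N,O-dianion of F4 (Z-enolate) | [Li+].[Li+].[O-]/C(=C\c1c[n-]c2cc(CC=C(C)C)ccc12)N1C(=O)OC[C@H]1Cc1ccccc1
F6 | step 4 | (4R)-4-benzyl-3-{(2S)-3-hydroxy-3-methyl-2-[6-(3-methylbut-2-en-1-yl)-1H-indol-3-yl]butanoyl}-1,3-oxazolidin-2-one | O=C(N1C(=O)OC[C@H]1Cc1ccccc1)[C@@H](c1c[nH]c2cc(CC=C(C)C)ccc12)C(C)(C)O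
F7 | step 5 | (2S)-3-methyl-2-[6-(3-methylbut-2-en-1-yl)-1H-indol-3-yl]-3-[(triethylsilyl)oxy]butanoic acid | OC(=O)[C@@H](c1c[nH]c2cc(CC=C(C)C)ccc12)C(C)(C)O[Si](CC)(CC)CC
F8 | step 1 | 6-bromo-1-(triisopropylsilyl)-1H-indole | CC(C)[Si](C(C)C)(C(C)C)n1ccc2ccc(Br)cc21
F9 | step 1 | 6-lithio-1-(triisopropylsilyl)-1H-indole | [Li]c1ccc2ccn([Si](C(C)C)(C(C)C)C(C)C)c2c1
F10 | step 1 | 6-(3-methylbut-2-en-1-yl)-1-(triisopropylsilyl)-1H-indole | CC(C)=CCc1ccc2ccn([Si](C(C)C)(C(C)C)C(C)C)c2c1
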